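**Assumptions:** The target is the erythro (meso-like) isomer, S at the carbon bearing the guaiacylmethyl group and R at the carbon bearing the syringylmethyl group. The sense of induction of the new catalytic step cannot be predicted, so the ligand antipode is chosen by correlation.

## Retrosynthetic overview

1. Both stereocentres come from one meso C6 unit: maleic anhydride (1) → dimethylmaleic anhydride (2) → cis-2,3-dimethylsuccinic anhydride (3), which fixes the relative configuration.
2. Aryl partners: catechol (4) → 5 → 6 → guaiacyl bromide 7; resorcinol (8) → 9 → 10 → 11 → syringyl bromide 12.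
3. Disconnection A (sets absolute configuration): ArA–C(acyl) bond by Ni-catalysed enantioselective desymmetrising cross-electrophile coupling of 3 + 7 → keto acid 13.
4. Disconnection B: 13 → 14 → 15 → iodide 16, then ArB–CH2 bond by Pd Negishi coupling with 12 → 17.
5. Rings: both benzene rings are bought; no ring of the target is constructed. The only ring made is the anhydride (2/3), opened in the key step. Global hydrogenolysis 17 → 18 (target).

## Route

### Core fragment

**Step 1**
Reactants: 1, maleic anhydride (2 equiv)
Product: 2, 2,3-dimethylmaleic anhydride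
Conditions: 2-aminopyridine (0.5 equiv), AcOH, reflux; then 2 M H2SO4, reflux
Reagents that add atoms: none (both C4 units come from 1; 2 CO2 are lost; 2-aminopyridine is a recovered mediator)
Why: Known aminopyridine-mediated decarboxylative dimerisation of maleic anhydride (Michael addition, double decarboxylation, hydrolysis of the imide intermediate).

**Step 2**
Reactants: 2, 2,3-dimethylmaleic anhydride
Product: 3, cis-(meso)-2,3-dimethylsuccinic anhydride, (3R,4S)-3,4-dimethyloxolane-2,5-dione
Conditions: H2 (4 bar), 10% Pd/C, EtOAc, rt
Reagents that add atoms: none (H2 only)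
Why: Heterogeneous catalytic hydrogenation adds H2 syn to one face of the ring alkene, giving only the cis (meso) anhydride; this fixes the relative configuration of both stereocentres.

### Guaiacyl fragment

**Step 3**
Reactants: 4, catechol
Product: 5, guaiacol (2-methoxyphenol)
Conditions: MeI (1.0 equiv), K2CO3 (1.05 equiv), acetone, reflux; distil
Reagents that add atoms: iodomethane, CI
Why: Williamson mono-O-methylation; the catechol mono-anion is more acidic and more reactive than guaiacol, so limiting MeI favours the mono-ether.

**Step 4**
Reactants: 5, guaiacol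
Product: 6, 4-bromo-2-methoxyphenol
Conditions: NBS (1.0 equiv), MeCN, 0 °C → rt
Reagents that add atoms: N-bromosuccinimide, O=C1CCC(=O)N1Br
Why: Electrophilic aromatic bromination para to the free OH, which is a stronger director than OMe.

**Step 5**
Reactants: 6, 4-bromo-2-methoxyphenol
Product: 7, 1-(benzyloxy)-4-bromo-2-methoxybenzene
Conditions: BnBr, K2CO3, DMF, rt
Reagents that add atoms: benzyl bromide, BrCc1ccccc1
Why: Williamson O-benzylation; the benzyl ether survives organometallic steps and is removed by hydrogenolysis at the end.

### Syringyl fragment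

**Step 6**
Reactants: 8, resorcinol
Product: 9, 1,3-dimethoxybenzene
Conditions: MeI (2.5 equiv), K2CO3, acetone, reflux
Reagents that add atoms: iodomethane, CI
Why: Exhaustive Williamson O-methylation.

**Step 7**
Reactants: 9, 1,3-dimethoxybenzene
Product: 10, 2,6-dimethoxyphenol
Conditions: n-BuLi, THF, 0 °C → rt; B(OMe)3, −78 °C → rt; then 30% H2O2, AcOH, 0 °C
Reagents that add atoms: hydrogen peroxide, OO (phenolic O)
Why: Directed ortho-metalation at C2 (between the two OMe groups), then borylation and oxidation of the aryl borate to the phenol.

**Step 8**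
Reactants: 10, 2,6-dimethoxyphenol
Product: 11, 4-bromo-2,6-dimethoxyphenol
Conditions: NBS (1.0 equiv), cat. NaH, CHCl3, −45 °C → rt
Reagents that add atoms: N-bromosuccinimide, O=C1CCC(=O)N1Br
Why: Electrophilic bromination of the phenol(ate) at the open para position, directed by the OH group.

**Step 9**
Reactants: 11, 4-bromo-2,6-dimethoxyphenol
Product: 12, 2-(benzyloxy)-5-bromo-1,3-dimethoxybenzene
Conditions: BnBr, K2CO3, DMF, 50 °C
Reagents that add atoms: benzyl bromide, BrCc1ccccc1
Why: Williamson O-benzylation of the hindered phenol.

### Fragment union and endgame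

**Step 10 (key step, new)**
Reactants: 3, cis-2,3-dimethylsuccinic anhydride (1.5 equiv); 7, 1-(benzyloxy)-4-bromo-2-methoxybenzene
Product: 13, (2S,3R)-4-[4-(benzyloxy)-3-methoxyphenyl]-2,3-dimethyl-4-oxobutanoic acid
Conditions: NiBr2·glyme (10 mol%), iPr-BiOX (12 mol%; the enantiomer found by correlation to lead to (2S,3R)-13), Mn (3 equiv), MgCl2 (1 equiv), NaI (25 mol%), DMA/THF, 5 °C; then 1 M HCl. Upgrade ee by crystallising the 1-phenylethylammonium salt.
Reagents that add atoms: none
Why: Proposed new method: an enantioselective desymmetrising reductive acyl–aryl cross-electrophile coupling of a meso anhydride with an aryl bromide. Ni(0)L* inserts into one of the two enantiotopic C(acyl)–O bonds to give a chelated acyl-Ni(II) carboxylate; Mn reduces it to acyl-Ni(I), which adds ArBr, and C(acyl)–C(aryl) reductive elimination from Ni(III) releases the keto-carboxylate. Cleaving the C(=O)–O bond next to the (R)-carbon gives (2S,3R)-13; no base or organometallic nucleophile is present, so the α-centres and the benzyl ether are untouched. Closest known reaction types are racemic Ni-catalysed reductive ketone synthesis from anhydrides plus organic halides, and Ni/Pd/Rh-catalysed enantioselective desymmetrisation of cyclic meso anhydrides with organozincs (or Ni/photoredox with benzyl trifluoroborates).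

**Step 11**
Reactants: 13
Product: 14, (2S,3S)-4-[4-(benzyloxy)-3-methoxyphenyl]-2,3-dimethylbutanoic acid
Conditions: Et3SiH (3 equiv), TFA/CH2Cl2 (1:4), 0 °C → rt
Reagents that add atoms: none
Why: Ionic hydrogenation of the electron-rich aryl ketone (protonation, hydride transfer, ionisation of the p-alkoxybenzylic alcohol or lactone, second hydride transfer). Both stereocentres are unchanged; the C3 descriptor changes from R to S only because CIP priorities change.

**Step 12**
Reactants: 14
Product: 15, (2S,3S)-4-[4-(benzyloxy)-3-methoxyphenyl]-2,3-dimethylbutan-1-ol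
Conditions: BH3·THF, THF, 0 °C → rt; MeOH quench
Reagents that add atoms: none
Why: Chemoselective, non-basic borane reduction of the carboxylic acid; no epimerisation, and no enolisable centre remains afterwards.

**Step 13**
Reactants: 15
Product: 16, 1-(benzyloxy)-4-[(2S,3S)-4-iodo-2,3-dimethylbutyl]-2-methoxybenzene
Conditions: I2, PPh3, imidazole, CH2Cl2, 0 °C → rt
Reagents that add atoms: iodine, II
Why: Appel-type iodination of the primary alcohol (SN2 at CH2; stereocentres not involved).

**Step 14 (key step)**
Reactants: 16; 12, 2-(benzyloxy)-5-bromo-1,3-dimethoxybenzene (1.2 equiv)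
Product: 17, 2-(benzyloxy)-5-{(2R,3S)-4-[4-(benzyloxy)-3-methoxyphenyl]-2,3-dimethylbutyl}-1,3-dimethoxybenzene
Conditions: Zn dust (TMSCl/BrCH2CH2Br-activated), LiCl, THF, 40 °C; then 12, Pd(OAc)2 (2 mol%), SPhos (4 mol%), THF/NMP, 50 °C
Reagents that add atoms: none
Why: LiCl-mediated zinc insertion into the primary iodide, then Pd/biarylphosphine Negishi sp3–sp2 coupling, where fast reductive elimination outcompetes β-hydride elimination. The β-stereocentre is untouched; its descriptor changes from S to R by CIP priority only.

**Step 15**
Reactants: 17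
Product: 18, 4-[(2R,3S)-4-(4-hydroxy-3-methoxyphenyl)-2,3-dimethylbutyl]-2,6-dimethoxyphenol (target)
Conditions: H2 (1 atm), 10% Pd/C, EtOAc/MeOH, rt
Reagents that add atoms: none
Why: Hydrogenolysis of both aryl benzyl ethers; methyl ethers and the saturated chain are inert.

## Compound list

1 | maleic anhydride | O=C1OC(=O)C=C1 | starting material
2 | 2,3-dimethylmaleic anhydride | CC1=C(C)C(=O)OC1=O | intermediate
3 | cis-(meso)-2,3-dimethylsuccinic anhydride, (3R,4S) | C[C@H]1C(=O)OC(=O)[C@H]1C | intermediate
4 | catechol | Oc1ccccc1O | starting material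
5 | guaiacol | COc1ccccc1O | intermediate
6 | 4-bromo-2-methoxyphenol | COc1cc(Br)ccc1O | intermediate
7 | 1-(benzyloxy)-4-bromo-2-methoxybenzene | COc1cc(Br)ccc1OCc1ccccc1 | intermediate
8 | resorcinol | Oc1cccc(O)c1 | starting material
9 | 1,3-dimethoxybenzene | COc1cccc(OC)c1 | intermediate
10 | 2,6-dimethoxyphenol | COc1cccc(OC)c1O | intermediate
11 | 4-bromo-2,6-dimethoxyphenol | COc1cc(Br)cc(OC)c1O | intermediate
12 | 2-(benzyloxy)-5-bromo-1,3-dimethoxybenzene | COc1cc(Br)cc(OC)c1OCc1ccccc1 | intermediate
13 | (2S,3R)-4-[4-(benzyloxy)-3-methoxyphenyl]-2,3-dimethyl-4-oxobutanoic acid | COc1cc(C(=O)[C@H](C)[C@H](C)C(=O)O)ccc1OCc1ccccc1 | intermediate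
14 | (2S,3S)-4-[4-(benzyloxy)-3-methoxyphenyl]-2,3-dimethylbutanoic acid | COc1cc(C[C@H](C)[C@H](C)C(=O)O)ccc1OCc1ccccc1 | intermediate
15 | (2S,3S)-4-[4-(benzyloxy)-3-methoxyphenyl]-2,3-dimethylbutan-1-ol | COc1cc(C[C@H](C)[C@H](C)CO)ccc1OCc1ccccc1 | intermediate
16 | 1-(benzyloxy)-4-[(2S,3S)-4-iodo-2,3-dimethylbutyl]-2-methoxybenzene | COc1cc(C[C@H](C)[C@H](C)CI)ccc1OCc1ccccc1 | intermediate
17 | 2-(benzyloxy)-5-{(2R,3S)-4-[4-(benzyloxy)-3-methoxyphenyl]-2,3-dimethylbutyl}-1,3-dimethoxybenzene | COc1cc(C[C@H](C)[C@H](C)Cc2cc(OC)c(OCc3ccccc3)c(OC)c2)ccc1OCc1ccccc1 | intermediate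
18 | 4-[(2R,3S)-4-(4-hydroxy-3-methoxyphenyl)-2,3-dimethylbutyl]-2,6-dimethoxyphenol | COc1cc(C[C@H](C)[C@H](C)Cc2cc(OC)c(O)c(OC)c2)ccc1O | target

## Summary

Total step count: 15.

Longest linear sequence: 9 steps (steps 3–5, then 10–15; catechol → target). The other branches are 8 steps (maleic anhydride) and 6 steps (resorcinol).

Three steps most likely to fail:

1. **Step 10 (proposed new desymmetrising Ni cross-electrophile coupling).** Risks are low ee, aryl homocoupling or hydrodehalogenation, and decarbonylation of the acyl-nickel. Fallback (known chemistry): abandon the reductive manifold. Preform the arylzinc from 7 (n-BuLi, −78 °C; then ZnCl2) and use the established redox-neutral Rh(I)/chiral phosphoramidite desymmetrisation of cyclic meso anhydrides with arylzinc reagents on 3, giving the same keto acid 13.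

2. **Step 11 (ionic hydrogenation).** Risks are epimerisation α to the ketone (enol or styrene pathway), partial loss of the benzyl ether in TFA, and stalling at the γ-aryl lactone. Fallback: heterogeneous hydrogenolysis (H2, Pd/C, AcOH, cat. HClO4), accepting loss of the benzyl group, to give the phenol acid. Re-benzylate both O–H groups (BnBr, K2CO3) and reduce the benzyl ester with LiAlH4 to rejoin the route at 15.

3. **Step 14 (alkylzinc formation and Negishi coupling).** Risks are sluggish zinc insertion into the β-branched iodide, protodezincation, and β-hydride elimination or isomerisation with the electron-rich bromide. Fallback: form the ArB–C bond by carbonyl addition. Oxidise 15 to the aldehyde (Dess–Martin), add the aryl Grignard from 12 at −78 °C, and let the final H2/Pd-C step (with cat. acid) remove the benzylic OH together with both benzyl ethers.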